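**Retrosynthetic overview**

1. Guaiane numbering is used: ring A (cyclopentenone) = C-1 (ring-fusion CH), C-2 (CH2), C-3 (C=O), C-4 (=CMe), C-5; ring B (cycloheptane) = C-1, C-5 to C-10. The C-8 methacrylate and C-11 acetate are put on the diol last.
2. Ring A is opened at C-1–C-2 and C-3–C-4. The enabling feature: in ring A the CH2–C=O pair (C-2, C-3) bridges the two ends of the allyl triad C-1/C-5/C-4, and C-4 is sp2 in the target. An oxygen on C-4 of a 1-(cyclohept-1-enyl)ethanol is therefore a traceless handle: as an ethynyl ether it passes the two-carbon unit to C-1 by [3,3] shift (chirality transfer C-4 → C-1), and the ketene carbon formed then returns to C-4.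
3. Ring B: ring-closing metathesis (C-1=C-5) of an α-methylene ketone with a terminal vinyl group, then CBS reduction to the (S)-carbinol at C-4; the C-8/C-11 diol is held in a temporary acetonide ring.
4. Acyclic chain: Evans syn-aldol (C-7–C-8 bond, sets C-7 and C-8) between a 4-bromopent-4-enoyl imide and (S)-3-methylpent-4-enal (C-10 from an auxiliary-controlled vinyl 1,4-addition); C-11 carbinol from the ester and MeMgBr.
5. Order of ring formation: acetonide (temporary) → ring B (metathesis) → ring A (key step) → acetonide removed.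

Key step: step 14

Remark: 4-bromopent-4-enoic acid and both 4-benzyloxazolidin-2-ones are taken as purchasable; the (E)-ethylidene geometry drawn for 26 and 27 is the one expected from the methyl-outside transition state, and either geometry would converge on 28.

**Route**

Step 1
Reactants: 1 enantiopure 4-benzyloxazolidin-2-one; 2 (E)-but-2-enoyl chloride
Product: 4 4-benzyl-3-[(E)-but-2-enoyl]oxazolidin-2-one, via lithium oxazolidinide 3 (not isolated)
Conditions: n-BuLi, THF, −78 °C; then 2, −78 → 0 °C
Reagents that add atoms: none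
Why: N-acylation of the lithiated oxazolidinone by the acid chloride (standard imide formation) should be clean at low temperature and creates no stereocenter.

Step 2
Reactants: 4 4-benzyl-3-[(E)-but-2-enoyl]oxazolidin-2-one
Product: 5 4-benzyl-3-[(3S)-3-methylpent-4-enoyl]oxazolidin-2-one
Conditions: vinylMgBr (1.5 equiv), CuBr·SMe2 (0.2 equiv), THF, −78 → −30 °C; aq. NH4Cl
Reagents that add atoms: vinylmagnesium bromide, C=C[Mg]Br
Why: Copper-catalysed conjugate (1,4-) addition of vinylMgBr to the magnesium-chelated s-cis N-enoyl imide should place the vinyl group on the alkene face opposite to the benzyl group of the auxiliary, which, with the auxiliary enantiomer chosen for the required face, sets the methyl-bearing stereocenter (future C-10) as (S).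

Step 3
Reactants: 5 4-benzyl-3-[(3S)-3-methylpent-4-enoyl]oxazolidin-2-one
Product: 6 (3S)-3-methylpent-4-en-1-ol
Conditions: LiBH4, Et2O, H2O (1 equiv), 0 °C
Reagents that add atoms: none
Why: Reductive cleavage of the imide with LiBH4 (hydride attack at the exocyclic carbonyl) should release the primary alcohol and the recoverable auxiliary without touching the non-epimerisable β-stereocenter or the alkene.

Step 4
Reactants: 6 (3S)-3-methylpent-4-en-1-ol
Product: 7 (3S)-3-methylpent-4-enal
Conditions: TEMPO (cat.), PhI(OAc)2, CH2Cl2, rt; washed, dried and used as a CH2Cl2 solution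
Reagents that add atoms: none
Why: TEMPO-catalysed oxidation with PhI(OAc)2 as terminal oxidant (oxoammonium oxidation) should stop at the aldehyde under nearly neutral conditions, and the stereocenter is β to the carbonyl and cannot epimerise.

Step 5
Reactants: 8 4-bromopent-4-enoic acid; 9 (S)-4-benzyloxazolidin-2-one
Product: 11 (S)-4-benzyl-3-(4-bromopent-4-enoyl)oxazolidin-2-one, via mixed pivalic anhydride 10 (not isolated)
Conditions: PivCl, Et3N, THF, −20 °C; then LiCl, 9, −20 °C → rt
Reagents that add atoms: none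
Why: Acylation of the oxazolidinone by the in situ mixed pivalic anhydride under LiCl/Et3N activation is the standard mild imide synthesis, leaves the vinyl bromide untouched and forms no stereocenter.

Step 6
Reactants: 11 (S)-4-benzyl-3-(4-bromopent-4-enoyl)oxazolidin-2-one; 7 (3S)-3-methylpent-4-enal
Product: 13 (S)-4-benzyl-3-[(2S,3R,5S)-2-(2-bromoprop-2-en-1-yl)-3-hydroxy-5-methylhept-6-enoyl]oxazolidin-2-one, via boron enolate 12 (not isolated)
Conditions: Bu2BOTf, iPr2NEt, CH2Cl2, −78 → 0 °C; then 7, −78 → 0 °C; H2O2, MeOH, pH 7 buffer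
Reagents that add atoms: none
Why: Evans syn-aldol reaction: the (Z)-boron enolate reacts through a closed Zimmerman–Traxler chair in which the (S)-benzyl auxiliary shields one enolate face, so C-7 (S) and C-8 (R) should be set together under auxiliary control, the remote methyl stereocenter of the aldehyde having little influence.

Step 7
Reactants: 13 (S)-4-benzyl-3-[(2S,3R,5S)-2-(2-bromoprop-2-en-1-yl)-3-hydroxy-5-methylhept-6-enoyl]oxazolidin-2-one
Product: 14 methyl (2S,3R,5S)-2-(2-bromoprop-2-en-1-yl)-3-hydroxy-5-methylhept-6-enoate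
Conditions: MeMgBr (1.5 equiv), MeOH–CH2Cl2, 0 °C (MeOMgBr formed in situ)
Reagents that add atoms: methanol, CO
Why: Transesterification of the imide with bromomagnesium methoxide (exocyclic acyl cleavage) should give the methyl ester under conditions mild enough to avoid retro-aldol cleavage or epimerisation at C-7.

Step 8
Reactants: 14 methyl (2S,3R,5S)-2-(2-bromoprop-2-en-1-yl)-3-hydroxy-5-methylhept-6-enoate
Product: 16 (3S,4R,6S)-3-(2-bromoprop-2-en-1-yl)-2,6-dimethyloct-7-ene-2,4-diol, via methyl ketone 15 (not isolated)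
Conditions: MeMgBr (5 equiv), THF, 0 °C → rt; aq. NH4Cl
Reagents that add atoms: methylmagnesium bromide, C[Mg]Br
Why: Double Grignard addition of MeMgBr to the ester through ketone 15 should give the tertiary carbinol (C-11) while the vinyl bromide stays inert, and no stereocenter is created.

Step 9
Reactants: 16 (3S,4R,6S)-3-(2-bromoprop-2-en-1-yl)-2,6-dimethyloct-7-ene-2,4-diol
Product: 17 (5S,6R)-5-(2-bromoprop-2-en-1-yl)-2,2,4,4-tetramethyl-6-[(2S)-2-methylbut-3-en-1-yl]-1,3-dioxane
Conditions: 2,2-dimethoxypropane, PPTS (cat.), CH2Cl2, rt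
Reagents that add atoms: 2,2-dimethoxypropane, COC(C)(C)OC
Why: Acid-catalysed transketalisation joins the secondary and tertiary hydroxyl groups in a six-membered acetonide (temporary ring) that masks both against the strong bases of steps 10, 13 and 14; the acetal carbon carries two methyl groups and is not a stereocenter.

Step 10
Reactants: 17 (5S,6R)-5-(2-bromoprop-2-en-1-yl)-2,2,4,4-tetramethyl-6-[(2S)-2-methylbut-3-en-1-yl]-1,3-dioxane
Product: 19 3-{[(5S,6R)-2,2,4,4-tetramethyl-6-[(2S)-2-methylbut-3-en-1-yl]-1,3-dioxan-5-yl]methyl}but-3-en-2-one, via vinyllithium 18 (not isolated)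
Conditions: t-BuLi (2.1 equiv), Et2O, −78 °C; then N-methoxy-N-methylacetamide, −78 → 0 °C; aq. NH4Cl
Reagents that add atoms: N-methoxy-N-methylacetamide, CC(=O)N(C)OC
Why: Bromine–lithium exchange gives the alkenyllithium 18, which is acylated by the Weinreb amide (Weinreb ketone synthesis) through a stable chelated tetrahedral intermediate, so the α-methylene ketone is released only on work-up.

Step 11
Reactants: 19 3-{[(5S,6R)-2,2,4,4-tetramethyl-6-[(2S)-2-methylbut-3-en-1-yl]-1,3-dioxan-5-yl]methyl}but-3-en-2-one
Product: 20 acetonide of 1-[(3S,5R,6S)-5-hydroxy-6-(2-hydroxypropan-2-yl)-3-methylcyclohept-1-en-1-yl]ethan-1-one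
Conditions: second-generation Hoveyda–Grubbs catalyst RuCl2(H2IMes)(=CH–C6H4–2-OiPr) (5 mol%), toluene (0.002 M), 80 °C
Reagents that add atoms: none
Why: Ring-closing metathesis should start at the terminal vinyl group and close ring B onto the 1,1-disubstituted enone olefin with loss of ethene, a seven-membered trisubstituted cycloalkene being within the scope of second-generation ruthenium carbenes at high dilution.

Step 12
Reactants: 20 acetonide of 1-[(3S,5R,6S)-5-hydroxy-6-(2-hydroxypropan-2-yl)-3-methylcyclohept-1-en-1-yl]ethan-1-one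
Product: 21 acetonide of (1S)-1-[(3S,5R,6S)-5-hydroxy-6-(2-hydroxypropan-2-yl)-3-methylcyclohept-1-en-1-yl]ethan-1-ol
Conditions: (R)-2-methyl-CBS-oxazaborolidine (0.2 equiv), catecholborane, toluene, −78 °C
Reagents that add atoms: none
Why: Corey–Bakshi–Shibata reduction is reagent-controlled: with the (R)-oxazaborolidine the cycloalkenyl group acts as the large and the methyl group as the small substituent, which should give the (S)-carbinol at C-4 (as with aryl methyl ketones), catecholborane being chosen to avoid hydroboration of the alkene.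

Step 13
Reactants: 21 acetonide of (1S)-1-[(3S,5R,6S)-5-hydroxy-6-(2-hydroxypropan-2-yl)-3-methylcyclohept-1-en-1-yl]ethan-1-ol
Product: 23 (E)-1,2-dichloroethenyl ether of alcohol 21, via potassium alkoxide 22 (not isolated)
Conditions: KH (2.2 equiv), THF, 0 °C; then Cl2C=CHCl (1.3 equiv), 0 °C → rt
Reagents that add atoms: trichloroethylene, ClC=C(Cl)Cl
Why: The potassium alkoxide adds to dichloroacetylene generated in situ from trichloroethylene and KH (the established route to (E)-1,2-dichlorovinyl ethers as stable precursors of alkynyl ethers), a reaction at oxygen that leaves the C-4 configuration untouched.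

Step 14
Reactants: 23 (E)-1,2-dichloroethenyl ether of alcohol 21
Product: 28 acetonide of (5S,6R,8S,8aR)-6-hydroxy-5-(2-hydroxypropan-2-yl)-3,8-dimethyl-4,5,6,7,8,8a-hexahydroazulen-2(1H)-one, via chloroalkynyl ether 24 (not isolated), via lithium alkynyl ether 25 (not isolated), via lithium ynolate 26 (not isolated), via ketene 27 (not isolated)
Conditions: n-BuLi (2.3 equiv), Et2O, −78 → −40 °C; 2,6-di-tert-butyl-4-methylphenol (1.3 equiv), −78 °C; EtAlCl2 (3 equiv), CH2Cl2, −78 → −30 °C; aq. NaHCO3
Reagents that add atoms: none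
Why: Proposed new method: n-BuLi converts the dichlorovinyl ether via 24 into the lithium alkynyl ether 25, whose [3,3]-sigmatropic shift (ynol-ether Claisen rearrangement, the closest known reaction type, known for simple allyl alkynyl ethers at −78 °C with trapping of the ynolate or ketene by alcohols) forms the C-1–C-2 bond and gives ynolate 26; C-protonation by the hindered phenol gives ketene 27, and EtAlCl2 then makes its carbonyl carbon C-3 electrophilic enough to be attacked by the ethylidene carbon C-4, as in Lewis-acid-promoted ketene–alkene additions and in the classical cyclization of 4-alkenoyl cations to cyclopentenones. Because the one-carbon tether forbids collapse to a cyclobutanone, the tertiary C-5 cation should lose H-4 to an Al–Et group (ethane), and protonation of the resulting dienolate at C-2 on work-up gives the conjugated enone. Ring A is closed in a cationic 5-endo-trig mode (C-3 onto C-4, Markovnikov, charge at tertiary C-5). The only new stereocenter, C-1, is set in the suprafacial sigmatropic step by the temporary (S)-carbinol carbon C-4: in the transition state with the C-4 methyl group outside (E-ethylidene) the oxygen lies on the ring face opposite to the C-10 methyl group and the acetonide, so chirality transfer and substrate bias are matched, and C-4 then becomes sp2 and leaves no trace. The step needs the sigmatropic shift to outrun other reactions of the acetylide, C-4 regioselectivity in the acylation and loss of H-4 in place of H-1 or H-6; these should be secured by the low barrier of ynol-ether rearrangements, by the trisubstituted ethylidene (only C-5 can carry a tertiary cation) and by the position of H-4 next to the developing enolate, while the base-sensitive esters are still absent at this stage.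

Step 15
Reactants: 28 acetonide of (5S,6R,8S,8aR)-6-hydroxy-5-(2-hydroxypropan-2-yl)-3,8-dimethyl-4,5,6,7,8,8a-hexahydroazulen-2(1H)-one
Product: 29 (5S,6R,8S,8aR)-6-hydroxy-5-(2-hydroxypropan-2-yl)-3,8-dimethyl-4,5,6,7,8,8a-hexahydroazulen-2(1H)-one
Conditions: AcOH/H2O/THF (3:1:1), 40 °C
Reagents that add atoms: none
Why: Mild aqueous acid hydrolysis of the strained tetramethyl-1,3-dioxane (acetal hydrolysis) should free the diol without dehydrating the tertiary carbinol or epimerising C-1.

Step 16
Reactants: 29 (5S,6R,8S,8aR)-6-hydroxy-5-(2-hydroxypropan-2-yl)-3,8-dimethyl-4,5,6,7,8,8a-hexahydroazulen-2(1H)-one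
Product: 30 (5S,6R,8S,8aR)-5-(2-hydroxypropan-2-yl)-3,8-dimethyl-2-oxo-1,2,4,5,6,7,8,8a-octahydroazulen-6-yl 2-methylprop-2-enoate
Conditions: methacrylic anhydride (1.5 equiv), Et3N, DMAP (0.2 equiv), CH2Cl2, 0 °C → rt
Reagents that add atoms: methacrylic anhydride, C=C(C)C(=O)OC(=O)C(C)=C
Why: DMAP-catalysed acylation should be selective for the secondary C-8 hydroxyl over the tertiary C-11 hydroxyl on steric grounds and proceeds with retention because the C–O bond is not broken.

Step 17
Reactants: 30 (5S,6R,8S,8aR)-5-(2-hydroxypropan-2-yl)-3,8-dimethyl-2-oxo-1,2,4,5,6,7,8,8a-octahydroazulen-6-yl 2-methylprop-2-enoate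
Product: 31 (5S,6R,8S,8aR)-5-(2-acetoxypropan-2-yl)-3,8-dimethyl-2-oxo-1,2,4,5,6,7,8,8a-octahydroazulen-6-yl 2-methylprop-2-enoate (CNP0318307.1)
Conditions: Ac2O (3 equiv), Sc(OTf)3 (5 mol%), MeCN, −20 °C
Reagents that add atoms: acetic anhydride, CC(=O)OC(C)=O
Why: Sc(OTf)3-catalysed acylation with Ac2O acetylates tertiary alcohols at low temperature by acyl transfer to oxygen (no C–O cleavage), which should give the tertiary acetate without elimination or change at any stereocenter.

**Compound list**

1 | 4-benzyloxazolidin-2-one (enantiopure; the SMILES of 1 and 3–5 omit the stereocenter of this auxiliary) | O=C1OCC(Cc2ccccc2)N1 | starting material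
2 | (E)-but-2-enoyl chloride | C/C=C/C(Cl)=O | starting material
3 | lithium 4-benzyl-2-oxooxazolidin-3-ide | O=C1OCC(Cc2ccccc2)N1[Li] | intermediate
4 | 4-benzyl-3-[(E)-but-2-enoyl]oxazolidin-2-one | C/C=C/C(=O)N1C(Cc2ccccc2)COC1=O | intermediate
5 | 4-benzyl-3-[(3S)-3-methylpent-4-enoyl]oxazolidin-2-one | C=C[C@@H](C)CC(=O)N1C(Cc2ccccc2)COC1=O | intermediate
6 | (3S)-3-methylpent-4-en-1-ol | C=C[C@@H](C)CCO | intermediate
7 | (3S)-3-methylpent-4-enal | C=C[C@@H](C)CC=O | intermediate
8 | 4-bromopent-4-enoic acid | C=C(Br)CCC(=O)O | starting material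
9 | (S)-4-benzyloxazolidin-2-one | O=C1OC[C@H](Cc2ccccc2)N1 | starting material
10 | 4-bromopent-4-enoic pivalic anhydride | C=C(Br)CCC(=O)OC(=O)C(C)(C)C | intermediate
11 | (S)-4-benzyl-3-(4-bromopent-4-enoyl)oxazolidin-2-one | C=C(Br)CCC(=O)N1[C@@H](Cc2ccccc2)COC1=O | intermediate
12 | (Z)-dibutylboron enolate of 11 | C=C(Br)C/C=C(\OB(CCCC)CCCC)N1[C@@H](Cc2ccccc2)COC1=O | intermediate
13 | (S)-4-benzyl-3-[(2S,3R,5S)-2-(2-bromoprop-2-en-1-yl)-3-hydroxy-5-methylhept-6-enoyl]oxazolidin-2-one | C=C[C@@H](C)C[C@@H](O)[C@H](CC(Br)=C)C(=O)N1[C@@H](Cc2ccccc2)COC1=O | intermediate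
14 | methyl (2S,3R,5S)-2-(2-bromoprop-2-en-1-yl)-3-hydroxy-5-methylhept-6-enoate | C=C[C@@H](C)C[C@@H](O)[C@H](CC(Br)=C)C(=O)OC | intermediate
15 | (3S,4R,6S)-3-(2-bromoprop-2-en-1-yl)-4-hydroxy-6-methyloct-7-en-2-one (present as its magnesium alkoxide) | C=C[C@@H](C)C[C@@H](O)[C@H](CC(Br)=C)C(C)=O | intermediate
16 | (3S,4R,6S)-3-(2-bromoprop-2-en-1-yl)-2,6-dimethyloct-7-ene-2,4-diol | C=C[C@@H](C)C[C@@H](O)[C@H](CC(Br)=C)C(C)(C)O | intermediate
17 | (5S,6R)-5-(2-bromoprop-2-en-1-yl)-2,2,4,4-tetramethyl-6-[(2S)-2-methylbut-3-en-1-yl]-1,3-dioxane | C=C[C@@H](C)C[C@H]1OC(C)(C)OC(C)(C)[C@H]1CC(Br)=C | intermediate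
18 | 2-lithioprop-2-en-1-yl analogue of 17 (vinyllithium) | C=C[C@@H](C)C[C@H]1OC(C)(C)OC(C)(C)[C@H]1CC([Li])=C | intermediate
19 | 3-{[(5S,6R)-2,2,4,4-tetramethyl-6-[(2S)-2-methylbut-3-en-1-yl]-1,3-dioxan-5-yl]methyl}but-3-en-2-one | C=C[C@@H](C)C[C@H]1OC(C)(C)OC(C)(C)[C@H]1CC(=C)C(C)=O | intermediate
20 | acetonide of 1-[(3S,5R,6S)-5-hydroxy-6-(2-hydroxypropan-2-yl)-3-methylcyclohept-1-en-1-yl]ethan-1-one | CC(=O)C1=C[C@@H](C)C[C@H]2OC(C)(C)OC(C)(C)[C@H]2C1 | intermediate
21 | acetonide of (1S)-1-[(3S,5R,6S)-5-hydroxy-6-(2-hydroxypropan-2-yl)-3-methylcyclohept-1-en-1-yl]ethan-1-ol | C[C@H](O)C1=C[C@@H](C)C[C@H]2OC(C)(C)OC(C)(C)[C@H]2C1 | intermediate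
22 | potassium alkoxide of 21 | C[C@H]([O-])C1=C[C@@H](C)C[C@H]2OC(C)(C)OC(C)(C)[C@H]2C1.[K+] | intermediate
23 | (E)-1,2-dichloroethenyl ether of alcohol 21 | C[C@H](O/C(Cl)=C\Cl)C1=C[C@@H](C)C[C@H]2OC(C)(C)OC(C)(C)[C@H]2C1 | intermediate
24 | chloroethynyl ether of alcohol 21 | C[C@H](OC#CCl)C1=C[C@@H](C)C[C@H]2OC(C)(C)OC(C)(C)[C@H]2C1 | intermediate
25 | lithioethynyl ether of alcohol 21 | C[C@H](OC#C[Li])C1=C[C@@H](C)C[C@H]2OC(C)(C)OC(C)(C)[C@H]2C1 | intermediate
26 | lithium ynolate: C-1 carries the C≡C–OLi group anti to the C-10 methyl group, (E)-ethylidene at C-5, acetonide unchanged | [Li]OC#C[C@@H]1[C@@H](C)C[C@H]2OC(C)(C)OC(C)(C)[C@H]2C/C1=C\C | intermediate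
27 | ketene from C-protonation of 26 | O=C=C[C@@H]1[C@@H](C)C[C@H]2OC(C)(C)OC(C)(C)[C@H]2C/C1=C\C | intermediate
28 | acetonide of (5S,6R,8S,8aR)-6-hydroxy-5-(2-hydroxypropan-2-yl)-3,8-dimethyl-4,5,6,7,8,8a-hexahydroazulen-2(1H)-one | CC1(C)O[C@@H]2C[C@H](C)[C@H]3CC(=O)C(C)=C3C[C@@H]2C(C)(C)O1 | intermediate
29 | (5S,6R,8S,8aR)-6-hydroxy-5-(2-hydroxypropan-2-yl)-3,8-dimethyl-4,5,6,7,8,8a-hexahydroazulen-2(1H)-one | O[C@@H]1C[C@H](C)[C@H]2CC(=O)C(C)=C2C[C@@H]1C(C)(C)O | intermediate
30 | (5S,6R,8S,8aR)-5-(2-hydroxypropan-2-yl)-3,8-dimethyl-2-oxo-1,2,4,5,6,7,8,8a-octahydroazulen-6-yl 2-methylprop-2-enoate | C=C(C)C(=O)O[C@@H]1C[C@H](C)[C@H]2CC(=O)C(C)=C2C[C@@H]1C(C)(C)O | intermediate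
31 | (5S,6R,8S,8aR)-5-(2-acetoxypropan-2-yl)-3,8-dimethyl-2-oxo-1,2,4,5,6,7,8,8a-octahydroazulen-6-yl 2-methylprop-2-enoate (CNP0318307.1) | C=C(C)C(=O)O[C@@H]1C[C@H](C)[C@H]2CC(=O)C(C)=C2C[C@@H]1C(C)(C)OC(C)=O | target

**Step count and risks**

Total steps: 17. Longest linear sequence: 16 (steps 1–4, then 6–17).

Step 14 (key step). The Lewis-acid-bound aldoketene may oligomerise or take up an ethyl group from aluminium. The C-5 cation may also lose the ring-fusion proton, with alkene migration towards C-1 and erosion of its configuration, or the acetonide may open. The fallback uses known chemistry and sets out from 23. The same n-BuLi treatment, followed by a methanol quench (the established trapping of the rearranged ynolate/ketene), should give the γ,δ-unsaturated methyl ester F1. LiOH hydrolysis gives the carboxylic acid F2, and oxalyl chloride converts it into the acid chloride F3. SnCl4 in CH2Cl2 at −78 °C then effects the classical intramolecular acylation of the ethylidene group to the β-chloro ketone F4. Et3N eliminates HCl across C-4/C-5 (E1cB; H-4 is the only acidic β-hydrogen), and the route is rejoined at 28.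

Step 11. The ruthenium carbene formed at the vinyl group may couple two substrate molecules faster than it engages the electron-poor 1,1-disubstituted enone olefin, or the catalyst may decay before ring closure. The fallback changes the order of events and sets out from 19. CBS reduction as in step 12 gives the acyclic (S)-allylic alcohol F5, whose electron-richer olefin with a free allylic hydroxyl group is the better metathesis partner. Ring closure of F5 with the same catalyst rejoins the route at 21.

Step 17. The tertiary carbinol may ionise under the Lewis acid, with elimination to an isopropenyl group, or the neighbouring methacrylate may migrate. The fallback sets out from diol 29. Exhaustive acetylation under basic conditions (Ac2O, DMAP, Et3N, 50 °C; no cationic pathway) gives the diacetate F6. Selective methanolysis of the less hindered secondary acetate (K2CO3, MeOH, 0 °C) gives the C-8 alcohol C-11 acetate F7. Methacrylation of F7 as in step 16 rejoins the route at the target 31.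

**Further compounds**

F1 | step 14 | methyl ester from methanol trapping of ketene 27 (acetonide, (E)-ethylidene) | COC(=O)C[C@@H]1[C@@H](C)C[C@H]2OC(C)(C)OC(C)(C)[C@H]2C/C1=C\C
F2 | step 14 | carboxylic acid from F1 | OC(=O)C[C@@H]1[C@@H](C)C[C@H]2OC(C)(C)OC(C)(C)[C@H]2C/C1=C\C
F3 | step 14 | acid chloride from F2 | ClC(=O)C[C@@H]1[C@@H](C)C[C@H]2OC(C)(C)OC(C)(C)[C@H]2C/C1=C\C
F4 | step 14 | β-chloro ketone (chloride at C-5, mixture at C-4 and C-5) | CC1(C)O[C@@H]2C[C@H](C)[C@H]3CC(=O)C(C)C3(Cl)C[C@@H]2C(C)(C)O1
F5 | step 11 | (2S)-3-{[(5S,6R)-2,2,4,4-tetramethyl-6-[(2S)-2-methylbut-3-en-1-yl]-1,3-dioxan-5-yl]methyl}but-3-en-2-ol | C=C[C@@H](C)C[C@H]1OC(C)(C)OC(C)(C)[C@H]1CC(=C)[C@H](C)O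
F6 | step 17 | diacetate of diol 29 | CC(=O)O[C@@H]1C[C@H](C)[C@H]2CC(=O)C(C)=C2C[C@@H]1C(C)(C)OC(C)=O
F7 | step 17 | C-11 acetate of diol 29 with free C-8 hydroxyl | O[C@@H]1C[C@H](C)[C@H]2CC(=O)C(C)=C2C[C@@H]1C(C)(C)OC(C)=O
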